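**Retrosynthetic overview**
1. Target 33 ← buffered global desilylation of hexa-TIPS enone 32 ← oxidation of allylic alcohol 31 ← Nozaki–Hiyama–Kishi coupling of C7 aldehyde 25 with enol triflate 29.
2. C3 aroyl group ← arylcerium addition to C3 aldehyde 18, then oxidation; C7 CHO ← the ester carried from the starting benzoate.
3. Dihydrofuran ring (the only ring formed; all four benzene rings are bought) ← acid-mediated benzylic etherification of phenol diol 16, with 2,3-trans set by C3.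
4. Key C2–C3 bond ← Evans syn-aldol of arylacetyl imide 10, carrying (R)-4-benzyl-oxazolidinone, with 4-TIPSO-benzaldehyde 12; this sets C3.
5. Arylacetic acid 7 ← methyl 2,4,6-trihydroxybenzoate by selective bis-silylation, O-allylation, Claisen rearrangement and oxidative cleavage.

Assumption: the target is taken as drawn, (2R,3R) with the 2-aryl and 3-aroyl groups trans. Abbreviations: TIPS = triisopropylsilyl, TIPSO = triisopropylsilyloxy, 4-TIPSO-phenyl = 4-(triisopropylsilyloxy)phenyl, MOM = methoxymethyl.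

**Step 1**
Reactants: 1 methyl 2,4,6-trihydroxybenzoate
Product: 2 methyl 2-hydroxy-4,6-bis(TIPSO)benzoate
Conditions: TIPSCl (2.1 equiv), imidazole, DMF, 0 °C → rt
Reagents that add atoms: TIPSCl, CC(C)[Si](Cl)(C(C)C)C(C)C
Why: Selective phenol silylation takes the 4-OH and one ortho OH, while the last ortho OH stays free because it is hydrogen-bonded to the ester carbonyl and hindered.

**Step 2**
Reactants: 2 methyl 2-hydroxy-4,6-bis(TIPSO)benzoate
Product: 3 methyl 2-(prop-2-en-1-yloxy)-4,6-bis(TIPSO)benzoate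
Conditions: allyl alcohol, PPh3, DIAD, THF, 0 °C → rt
Reagents that add atoms: allyl alcohol, C=CCO
Why: Mitsunobu etherification alkylates the acidic salicylate-type phenol under neutral conditions that leave aryl silyl ethers alone.

**Step 3**
Reactants: 3 methyl 2-(prop-2-en-1-yloxy)-4,6-bis(TIPSO)benzoate
Product: 4 methyl 2-hydroxy-3-(prop-2-en-1-yl)-4,6-bis(TIPSO)benzoate
Conditions: PhNEt2, 190 °C
Reagents that add atoms: none
Why: The aromatic Claisen rearrangement can deliver the allyl group only to the free ortho carbon (the other carries the ester), and it frees exactly the phenol that becomes the furan oxygen.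

**Step 4**
Reactants: 4 methyl 2-hydroxy-3-(prop-2-en-1-yl)-4,6-bis(TIPSO)benzoate
Product: 5 methyl 2-(methoxymethoxy)-3-(prop-2-en-1-yl)-4,6-bis(TIPSO)benzoate
Conditions: MOMCl, i-Pr2NEt, Bu4NI (cat.), CH2Cl2, 0 → 40 °C
Reagents that add atoms: chloromethyl methyl ether (MOMCl), COCCl
Why: MOM acetal formation masks the phenol (preventing later lactonisation onto the imide) with a group that acid removes while aryl TIPS ethers stay.

**Step 5**
Reactants: 5 methyl 2-(methoxymethoxy)-3-(prop-2-en-1-yl)-4,6-bis(TIPSO)benzoate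
Product: 6 methyl 2-(methoxymethoxy)-3-(2-oxoethyl)-4,6-bis(TIPSO)benzoate
Conditions: OsO4 (2 mol %), NaIO4, 2,6-lutidine, dioxane/H2O (3:1), rt
Reagents that add atoms: OsO4 (catalytic oxygen carrier), O=[Os](=O)(=O)=O; NaIO4 (terminal oxidant), [Na+].[O-]I(=O)(=O)=O
Why: Lemieux–Johnson oxidation (catalytic dihydroxylation then periodate cleavage) shortens the terminal alkene to the arylacetaldehyde without touching the arene.

**Step 6**
Reactants: 6 methyl 2-(methoxymethoxy)-3-(2-oxoethyl)-4,6-bis(TIPSO)benzoate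
Product: 7 2-[3-(methoxycarbonyl)-2-(methoxymethoxy)-4,6-bis(TIPSO)phenyl]acetic acid
Conditions: NaClO2, NaH2PO4, 2-methyl-2-butene, t-BuOH/H2O, 0 °C → rt
Reagents that add atoms: NaClO2, [Na+].[O-]Cl=O
Why: Pinnick oxidation converts only the aldehyde to the acid, the alkene scavenger removing HOCl before it can chlorinate the electron-rich ring.

**Step 7**
Reactants: 7 2-[3-(methoxycarbonyl)-2-(methoxymethoxy)-4,6-bis(TIPSO)phenyl]acetic acid; 8 (R)-4-benzyl-1,3-oxazolidin-2-one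
Product: 10 (4R)-4-benzyl-3-{2-[3-(methoxycarbonyl)-2-(methoxymethoxy)-4,6-bis(TIPSO)phenyl]acetyl}-1,3-oxazolidin-2-one, via mixed pivalic anhydride 9 (not isolated)
Conditions: PivCl, Et3N, THF, −20 °C; then 8, LiCl, −20 °C → rt
Reagents that add atoms: none
Why: Mixed-anhydride N-acylation of the oxazolidinone (LiCl/Et3N protocol) attaches the chiral auxiliary at the unhindered arylacetyl carbonyl under mild conditions.

**Step 8**
Reactants: 11 4-hydroxybenzaldehyde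
Product: 12 4-(TIPSO)benzaldehyde
Conditions: TIPSCl, imidazole, DMF, rt
Reagents that add atoms: TIPSCl, CC(C)[Si](Cl)(C(C)C)C(C)C
Why: Routine phenol silylation gives the aldol acceptor with the same fluoride-labile protection used throughout.

**Step 9**
Reactants: 10 (4R)-4-benzyl-3-{2-[3-(methoxycarbonyl)-2-(methoxymethoxy)-4,6-bis(TIPSO)phenyl]acetyl}-1,3-oxazolidin-2-one; 12 4-(TIPSO)benzaldehyde
Product: 14 (4R)-4-benzyl-3-{(2R,3R)-3-hydroxy-2-[3-(methoxycarbonyl)-2-(methoxymethoxy)-4,6-bis(TIPSO)phenyl]-3-(4-TIPSO-phenyl)propanoyl}-1,3-oxazolidin-2-one, via Z-dibutylboron enolate 13 (not isolated)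
Conditions: Bu2BOTf, i-Pr2NEt, CH2Cl2, −78 → 0 °C; 12, −78 → 0 °C; then pH 7 buffer, MeOH, H2O2, 0 °C
Reagents that add atoms: none
Why: In this Evans syn-aldol the Z-boron enolate reacts through a Zimmerman–Traxler chair on the face away from the auxiliary benzyl group, forming the future C2–C3 bond and setting the α-carbon (future C3) as R; the carbinol centre (R) is re-set in step 11.

**Step 10**
Reactants: 14 aldol adduct
Product: 15 methyl 3-[(1R,2S)-1,3-dihydroxy-1-(4-TIPSO-phenyl)propan-2-yl]-2-(methoxymethoxy)-4,6-bis(TIPSO)benzoate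
Conditions: LiBH4, MeOH (1 equiv), THF, 0 °C
Reagents that add atoms: none
Why: Reductive cleavage of the imide by LiBH4 gives the 1,3-diol and returns the auxiliary, without epimerising the α-centre (its descriptor becomes S only by priority change) and without reducing the doubly ortho-substituted aryl ester.

**Step 11**
Reactants: 15 methyl 3-[(1R,2S)-1,3-dihydroxy-1-(4-TIPSO-phenyl)propan-2-yl]-2-(methoxymethoxy)-4,6-bis(TIPSO)benzoate
Product: 17 methyl (2R,3S)-3-(hydroxymethyl)-4,6-bis(TIPSO)-2-(4-TIPSO-phenyl)-2,3-dihydro-1-benzofuran-7-carboxylate (2,3-trans), via phenol triol 16 (not isolated)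
Conditions: conc. HCl (cat.), MeOH/THF (1:1), 40 °C
Reagents that add atoms: none
Why: Acid removes the MOM group and ionises the p-silyloxybenzylic alcohol, and the ortho phenol closes the five-membered ring in a reversible SN1 etherification that places the C2 aryl trans to the fixed C3 substituent, giving 2R.

**Step 12**
Reactants: 17 methyl (2R,3S)-3-(hydroxymethyl)-4,6-bis(TIPSO)-2-(4-TIPSO-phenyl)-2,3-dihydro-1-benzofuran-7-carboxylate
Product: 18 methyl (2R,3R)-3-formyl-4,6-bis(TIPSO)-2-(4-TIPSO-phenyl)-2,3-dihydro-1-benzofuran-7-carboxylate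
Conditions: Dess–Martin periodinane, NaHCO3, CH2Cl2, 0 °C → rt
Reagents that add atoms: none
Why: Buffered Dess–Martin oxidation gives the aldehyde without epimerising C3 (R now only by priority change); it is used at once.

**Step 13**
Reactants: 19 4-bromobenzene-1,3-diol
Product: 20 1-bromo-2,4-bis(TIPSO)benzene
Conditions: TIPSCl (2.2 equiv), imidazole, DMF, rt
Reagents that add atoms: TIPSCl, CC(C)[Si](Cl)(C(C)C)C(C)C
Why: Phenol silylation; the bulky TIPS groups also resist O-to-C silyl migration once the ring is metalated.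

**Step 14**
Reactants: 18 methyl (2R,3R)-3-formyl-4,6-bis(TIPSO)-2-(4-TIPSO-phenyl)-2,3-dihydro-1-benzofuran-7-carboxylate; 20 1-bromo-2,4-bis(TIPSO)benzene
Product: 23 methyl (2R,3S)-3-{[2,4-bis(TIPSO)phenyl](hydroxy)methyl}-4,6-bis(TIPSO)-2-(4-TIPSO-phenyl)-2,3-dihydro-1-benzofuran-7-carboxylate (2,3-trans; both carbinol epimers), via aryllithium 21 (not isolated), via arylcerium dichloride 22 (not isolated)
Conditions: 20, n-BuLi, THF, −78 °C; CeCl3, −78 °C; then 18, −78 °C; aq. NH4Cl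
Reagents that add atoms: none
Why: Bromine–lithium exchange and transmetalation give a weakly basic organocerium whose 1,2-addition to the aldehyde outruns enolisation at C3 and leaves the hindered ester alone; the new carbinol centre is oxidised away later.

**Step 15**
Reactants: 23 hydroxy ester
Product: 24 [2,4-bis(TIPSO)phenyl][(2R,3S)-7-(hydroxymethyl)-4,6-bis(TIPSO)-2-(4-TIPSO-phenyl)-2,3-dihydro-1-benzofuran-3-yl]methanol (both carbinol epimers)
Conditions: i-Bu2AlH (4 equiv), CH2Cl2, −78 → 0 °C; aq. potassium sodium tartrate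
Reagents that add atoms: none
Why: Hydride reduction of the aryl ester gives the benzylic alcohol under conditions that aryl silyl ethers tolerate; the acid-sensitive diol is carried on crude.

**Step 16**
Reactants: 24 diol
Product: 25 (2R,3R)-3-[2,4-bis(TIPSO)benzoyl]-4,6-bis(TIPSO)-2-(4-TIPSO-phenyl)-2,3-dihydro-1-benzofuran-7-carbaldehyde
Conditions: Dess–Martin periodinane (3 equiv), NaHCO3, CH2Cl2, 0 °C → rt
Reagents that add atoms: none
Why: Double Dess–Martin oxidation gives the C3 aryl ketone and the C7 aldehyde at once under buffered, non-basic conditions, so the trans (2R,3R) arrangement is kept.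

**Step 17**
Reactants: 26 1-(4-hydroxyphenyl)ethan-1-one
Product: 27 1-(4-TIPSO-phenyl)ethan-1-one
Conditions: TIPSCl, imidazole, DMF, rt
Reagents that add atoms: TIPSCl, CC(C)[Si](Cl)(C(C)C)C(C)C
Why: Routine phenol silylation.

**Step 18**
Reactants: 27 1-(4-TIPSO-phenyl)ethan-1-one
Product: 29 1-(4-TIPSO-phenyl)ethenyl trifluoromethanesulfonate, via potassium enolate 28 (not isolated)
Conditions: KN(SiMe3)2, THF, −78 °C; then PhNTf2, −78 → 0 °C
Reagents that add atoms: N-phenylbis(trifluoromethanesulfonimide) (PhNTf2), O=S(=O)(N(c1ccccc1)S(=O)(=O)C(F)(F)F)C(F)(F)F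
Why: O-Triflation of the methyl ketone enolate gives the 1-arylvinyl electrophile needed for the chromium-mediated coupling.

**Step 19**
Reactants: 25 keto aldehyde; 29 1-(4-TIPSO-phenyl)ethenyl trifluoromethanesulfonate
Product: 31 [2,4-bis(TIPSO)phenyl]{(2R,3R)-7-[1-hydroxy-2-(4-TIPSO-phenyl)prop-2-en-1-yl]-4,6-bis(TIPSO)-2-(4-TIPSO-phenyl)-2,3-dihydro-1-benzofuran-3-yl}methanone (both carbinol epimers), via alkenylchromium dichloride 30 (not isolated)
Conditions: 29 (3 equiv), CrCl2 (8 equiv), NiCl2 (2 mol %), DMF, rt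
Reagents that add atoms: none
Why: In the Nozaki–Hiyama–Kishi reaction, nickel-catalysed activation of the C–OTf bond and transfer to chromium give a non-basic alkenylchromium that adds only to the aldehyde, leaving the enolisable C3 ketone and its stereocentre untouched.

**Step 20**
Reactants: 31 allylic alcohol
Product: 32 1-{(2R,3R)-3-[2,4-bis(TIPSO)benzoyl]-4,6-bis(TIPSO)-2-(4-TIPSO-phenyl)-2,3-dihydro-1-benzofuran-7-yl}-2-(4-TIPSO-phenyl)prop-2-en-1-one
Conditions: Dess–Martin periodinane, NaHCO3, CH2Cl2, 0 °C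
Reagents that add atoms: none
Why: Dess–Martin oxidation of the doubly activated (allylic and benzylic) alcohol gives the 2-arylpropenone under neutral conditions.

**Step 21**
Reactants: 32 hexa-TIPS enone
Product: 33 1-[(2R,3R)-3-(2,4-dihydroxybenzoyl)-4,6-dihydroxy-2-(4-hydroxyphenyl)-2,3-dihydro-1-benzofuran-7-yl]-2-(4-hydroxyphenyl)prop-2-en-1-one
Conditions: Bu4NF, AcOH (1.2 equiv per fluoride), THF, 0 °C → rt; work-up at pH 5
Reagents that add atoms: none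
Why: Fluoride cleaves all six aryl Si–O bonds, and the acetic acid buffer keeps the phenols protonated so that neither oxa-Michael closure onto the methylene ketone nor enolisation or ring opening at C3 takes place.

**Compound list**
1 | methyl 2,4,6-trihydroxybenzoate | COC(=O)c1c(O)cc(O)cc1O | starting material
2 | methyl 2-hydroxy-4,6-bis(TIPSO)benzoate | COC(=O)c1c(O)cc(O[Si](C(C)C)(C(C)C)C(C)C)cc1O[Si](C(C)C)(C(C)C)C(C)C | intermediate
3 | methyl 2-(prop-2-en-1-yloxy)-4,6-bis(TIPSO)benzoate | COC(=O)c1c(OCC=C)cc(O[Si](C(C)C)(C(C)C)C(C)C)cc1O[Si](C(C)C)(C(C)C)C(C)C | intermediate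
4 | methyl 2-hydroxy-3-(prop-2-en-1-yl)-4,6-bis(TIPSO)benzoate | COC(=O)c1c(O)c(CC=C)c(O[Si](C(C)C)(C(C)C)C(C)C)cc1O[Si](C(C)C)(C(C)C)C(C)C | intermediate
5 | methyl 2-(methoxymethoxy)-3-(prop-2-en-1-yl)-4,6-bis(TIPSO)benzoate | COC(=O)c1c(OCOC)c(CC=C)c(O[Si](C(C)C)(C(C)C)C(C)C)cc1O[Si](C(C)C)(C(C)C)C(C)C | intermediate
6 | methyl 2-(methoxymethoxy)-3-(2-oxoethyl)-4,6-bis(TIPSO)benzoate | COC(=O)c1c(OCOC)c(CC=O)c(O[Si](C(C)C)(C(C)C)C(C)C)cc1O[Si](C(C)C)(C(C)C)C(C)C | intermediate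
7 | 2-[3-(methoxycarbonyl)-2-(methoxymethoxy)-4,6-bis(TIPSO)phenyl]acetic acid | COC(=O)c1c(OCOC)c(CC(=O)O)c(O[Si](C(C)C)(C(C)C)C(C)C)cc1O[Si](C(C)C)(C(C)C)C(C)C | intermediate
8 | (R)-4-benzyl-1,3-oxazolidin-2-one | O=C1N[C@H](Cc2ccccc2)CO1 | starting material
9 | mixed anhydride of acid 7 and pivalic acid | COC(=O)c1c(OCOC)c(CC(=O)OC(=O)C(C)(C)C)c(O[Si](C(C)C)(C(C)C)C(C)C)cc1O[Si](C(C)C)(C(C)C)C(C)C | intermediate (not isolated)
10 | (4R)-4-benzyl-3-{2-[3-(methoxycarbonyl)-2-(methoxymethoxy)-4,6-bis(TIPSO)phenyl]acetyl}-1,3-oxazolidin-2-one | COC(=O)c1c(OCOC)c(CC(=O)N2[C@H](Cc3ccccc3)COC2=O)c(O[Si](C(C)C)(C(C)C)C(C)C)cc1O[Si](C(C)C)(C(C)C)C(C)C | intermediate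
11 | 4-hydroxybenzaldehyde | O=Cc1ccc(O)cc1 | starting material
12 | 4-(TIPSO)benzaldehyde | O=Cc1ccc(O[Si](C(C)C)(C(C)C)C(C)C)cc1 | intermediate
13 | Z-dibutylboron enolate of imide 10 | CCCCB(CCCC)O/C(=C\c1c(OCOC)c(C(=O)OC)c(O[Si](C(C)C)(C(C)C)C(C)C)cc1O[Si](C(C)C)(C(C)C)C(C)C)N1[C@H](Cc2ccccc2)COC1=O | intermediate (not isolated)
14 | (4R)-4-benzyl-3-{(2R,3R)-3-hydroxy-2-[3-(methoxycarbonyl)-2-(methoxymethoxy)-4,6-bis(TIPSO)phenyl]-3-(4-TIPSO-phenyl)propanoyl}-1,3-oxazolidin-2-one | O=C1OC[C@@H](Cc2ccccc2)N1C(=O)[C@H](c1c(OCOC)c(C(=O)OC)c(O[Si](C(C)C)(C(C)C)C(C)C)cc1O[Si](C(C)C)(C(C)C)C(C)C)[C@@H](O)c1ccc(O[Si](C(C)C)(C(C)C)C(C)C)cc1 | intermediate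
15 | methyl 3-[(1R,2S)-1,3-dihydroxy-1-(4-TIPSO-phenyl)propan-2-yl]-2-(methoxymethoxy)-4,6-bis(TIPSO)benzoate | OC[C@H](c1c(OCOC)c(C(=O)OC)c(O[Si](C(C)C)(C(C)C)C(C)C)cc1O[Si](C(C)C)(C(C)C)C(C)C)[C@@H](O)c1ccc(O[Si](C(C)C)(C(C)C)C(C)C)cc1 | intermediate
16 | methyl 3-[(1R,2S)-1,3-dihydroxy-1-(4-TIPSO-phenyl)propan-2-yl]-2-hydroxy-4,6-bis(TIPSO)benzoate | OC[C@H](c1c(O)c(C(=O)OC)c(O[Si](C(C)C)(C(C)C)C(C)C)cc1O[Si](C(C)C)(C(C)C)C(C)C)[C@@H](O)c1ccc(O[Si](C(C)C)(C(C)C)C(C)C)cc1 | intermediate (not isolated)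
17 | methyl (2R,3S)-3-(hydroxymethyl)-4,6-bis(TIPSO)-2-(4-TIPSO-phenyl)-2,3-dihydro-1-benzofuran-7-carboxylate (2,3-trans) | COC(=O)c1c(O[Si](C(C)C)(C(C)C)C(C)C)cc(O[Si](C(C)C)(C(C)C)C(C)C)c2c1O[C@@H](c1ccc(O[Si](C(C)C)(C(C)C)C(C)C)cc1)[C@@H]2CO | intermediate
18 | methyl (2R,3R)-3-formyl-4,6-bis(TIPSO)-2-(4-TIPSO-phenyl)-2,3-dihydro-1-benzofuran-7-carboxylate | COC(=O)c1c(O[Si](C(C)C)(C(C)C)C(C)C)cc(O[Si](C(C)C)(C(C)C)C(C)C)c2c1O[C@@H](c1ccc(O[Si](C(C)C)(C(C)C)C(C)C)cc1)[C@@H]2C=O | intermediate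
19 | 4-bromobenzene-1,3-diol | Oc1ccc(Br)c(O)c1 | starting material
20 | 1-bromo-2,4-bis(TIPSO)benzene | Brc1ccc(O[Si](C(C)C)(C(C)C)C(C)C)cc1O[Si](C(C)C)(C(C)C)C(C)C | intermediate
21 | [2,4-bis(TIPSO)phenyl]lithium | [Li]c1ccc(O[Si](C(C)C)(C(C)C)C(C)C)cc1O[Si](C(C)C)(C(C)C)C(C)C | intermediate (not isolated)
22 | [2,4-bis(TIPSO)phenyl]cerium dichloride | Cl[Ce](Cl)c1ccc(O[Si](C(C)C)(C(C)C)C(C)C)cc1O[Si](C(C)C)(C(C)C)C(C)C | intermediate (not isolated)
23 | methyl (2R,3S)-3-{[2,4-bis(TIPSO)phenyl](hydroxy)methyl}-4,6-bis(TIPSO)-2-(4-TIPSO-phenyl)-2,3-dihydro-1-benzofuran-7-carboxylate (carbinol epimers) | COC(=O)c1c(O[Si](C(C)C)(C(C)C)C(C)C)cc(O[Si](C(C)C)(C(C)C)C(C)C)c2c1O[C@@H](c1ccc(O[Si](C(C)C)(C(C)C)C(C)C)cc1)[C@@H]2C(O)c1ccc(O[Si](C(C)C)(C(C)C)C(C)C)cc1O[Si](C(C)C)(C(C)C)C(C)C | intermediate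
24 | [2,4-bis(TIPSO)phenyl][(2R,3S)-7-(hydroxymethyl)-4,6-bis(TIPSO)-2-(4-TIPSO-phenyl)-2,3-dihydro-1-benzofuran-3-yl]methanol (carbinol epimers) | OCc1c(O[Si](C(C)C)(C(C)C)C(C)C)cc(O[Si](C(C)C)(C(C)C)C(C)C)c2c1O[C@@H](c1ccc(O[Si](C(C)C)(C(C)C)C(C)C)cc1)[C@@H]2C(O)c1ccc(O[Si](C(C)C)(C(C)C)C(C)C)cc1O[Si](C(C)C)(C(C)C)C(C)C | intermediate
25 | (2R,3R)-3-[2,4-bis(TIPSO)benzoyl]-4,6-bis(TIPSO)-2-(4-TIPSO-phenyl)-2,3-dihydro-1-benzofuran-7-carbaldehyde | O=Cc1c(O[Si](C(C)C)(C(C)C)C(C)C)cc(O[Si](C(C)C)(C(C)C)C(C)C)c2c1O[C@@H](c1ccc(O[Si](C(C)C)(C(C)C)C(C)C)cc1)[C@@H]2C(=O)c1ccc(O[Si](C(C)C)(C(C)C)C(C)C)cc1O[Si](C(C)C)(C(C)C)C(C)C | intermediate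
26 | 1-(4-hydroxyphenyl)ethan-1-one | CC(=O)c1ccc(O)cc1 | starting material
27 | 1-(4-TIPSO-phenyl)ethan-1-one | CC(=O)c1ccc(O[Si](C(C)C)(C(C)C)C(C)C)cc1 | intermediate
28 | potassium 1-(4-TIPSO-phenyl)ethen-1-olate | C=C([O-])c1ccc(O[Si](C(C)C)(C(C)C)C(C)C)cc1.[K+] | intermediate (not isolated)
29 | 1-(4-TIPSO-phenyl)ethenyl trifluoromethanesulfonate | C=C(OS(=O)(=O)C(F)(F)F)c1ccc(O[Si](C(C)C)(C(C)C)C(C)C)cc1 | intermediate
30 | [1-(4-TIPSO-phenyl)ethenyl]chromium dichloride | C=C([Cr](Cl)Cl)c1ccc(O[Si](C(C)C)(C(C)C)C(C)C)cc1 | intermediate (not isolated)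
31 | [2,4-bis(TIPSO)phenyl]{(2R,3R)-7-[1-hydroxy-2-(4-TIPSO-phenyl)prop-2-en-1-yl]-4,6-bis(TIPSO)-2-(4-TIPSO-phenyl)-2,3-dihydro-1-benzofuran-3-yl}methanone (carbinol epimers) | C=C(C(O)c1c(O[Si](C(C)C)(C(C)C)C(C)C)cc(O[Si](C(C)C)(C(C)C)C(C)C)c2c1O[C@@H](c1ccc(O[Si](C(C)C)(C(C)C)C(C)C)cc1)[C@@H]2C(=O)c1ccc(O[Si](C(C)C)(C(C)C)C(C)C)cc1O[Si](C(C)C)(C(C)C)C(C)C)c1ccc(O[Si](C(C)C)(C(C)C)C(C)C)cc1 | intermediate
32 | 1-{(2R,3R)-3-[2,4-bis(TIPSO)benzoyl]-4,6-bis(TIPSO)-2-(4-TIPSO-phenyl)-2,3-dihydro-1-benzofuran-7-yl}-2-(4-TIPSO-phenyl)prop-2-en-1-one | C=C(C(=O)c1c(O[Si](C(C)C)(C(C)C)C(C)C)cc(O[Si](C(C)C)(C(C)C)C(C)C)c2c1O[C@@H](c1ccc(O[Si](C(C)C)(C(C)C)C(C)C)cc1)[C@@H]2C(=O)c1ccc(O[Si](C(C)C)(C(C)C)C(C)C)cc1O[Si](C(C)C)(C(C)C)C(C)C)c1ccc(O[Si](C(C)C)(C(C)C)C(C)C)cc1 | intermediate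
33 | 1-[(2R,3R)-3-(2,4-dihydroxybenzoyl)-4,6-dihydroxy-2-(4-hydroxyphenyl)-2,3-dihydro-1-benzofuran-7-yl]-2-(4-hydroxyphenyl)prop-2-en-1-one (CNP0162111.1) | C=C(C(=O)c1c(O)cc(O)c2c1O[C@@H](c1ccc(O)cc1)[C@@H]2C(=O)c1ccc(O)cc1O)c1ccc(O)cc1 | target

**Step count**
Total: 21 steps. Longest linear sequence: 17 steps (1 → 33 through steps 1–7, 9–12, 14–16 and 19–21); steps 8, 13, 17 and 18 prepare the three coupling partners.

**The three steps most likely to fail, and their fallbacks**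

Step 9 (aldol). The enolate carbon sits next to an aryl ring with two ortho oxygen substituents, so enolisation or addition through the crowded boron chair may be slow or poorly selective. The fallback gives up auxiliary control in favour of an unencumbered dianion aldol followed by resolution. It sets out from acid 7 and aldehyde 12. Double deprotonation of 7 with LiN(i-Pr)2 (2.2 equiv, THF, −78 °C) and addition of 12 give the racemic anti hydroxy acid F1 (Ivanov-type aldol; the syn/anti ratio does not matter). BH3·SMe2 reduces the carboxylic acid, but not the aryl ester, to the racemic anti diol F2. The acid treatment of step 11 then converges both carbinol configurations on the racemic trans alcohol F3. Preparative chromatography on a chiral stationary phase separates the (2R,3S) enantiomer, which is compound 17, where the route is rejoined; the other enantiomer is discarded.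

Step 14 (aryl addition). Aldehyde 18 has an acidic C3–H with a β-aryloxy leaving group, so a basic aryl metal can epimerise it or open the ring, and the nucleophile is hindered by its ortho silyloxy group. The fallback replaces the polar organometallic by a non-basic chromium-mediated arylation. It sets out from bromide 20 and aldehyde 18. Aryllithium 21 is quenched with I2 to give 1-iodo-2,4-bis(TIPSO)benzene F4, which is coupled with 18 under Nozaki–Hiyama–Kishi conditions (CrCl2, catalytic NiCl2, DMF, rt). This gives alcohol 23 directly, where the route is rejoined.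

Step 21 (global desilylation). The liberated C6 phenoxide can add to the adjacent methylene ketone (isoflavanone formation), and the enone can polymerise. The fallback masks the enone during deprotection and regenerates it last under neutral conditions. It sets out from enone 32. Conjugate addition of PhSH (catalytic Et3N, CH2Cl2, 0 °C) gives the β-phenylthio ketone F5 as a mixture of side-chain epimers. Bu4NF/AcOH then removes the six silyl groups to give the hexaphenol sulfide F6. H2O2 in (CF3)2CHOH oxidises the sulfur selectively to the sulfoxide F7, and warming in dioxane (60 °C) causes syn-elimination of benzenesulfenic acid to give target 33.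

**Further compounds**
F1 | step 9 | racemic anti acid, (2R,3S) enantiomer drawn: 3-hydroxy-2-[3-(methoxycarbonyl)-2-(methoxymethoxy)-4,6-bis(TIPSO)phenyl]-3-(4-TIPSO-phenyl)propanoic acid | OC(=O)[C@H](c1c(OCOC)c(C(=O)OC)c(O[Si](C(C)C)(C(C)C)C(C)C)cc1O[Si](C(C)C)(C(C)C)C(C)C)[C@H](O)c1ccc(O[Si](C(C)C)(C(C)C)C(C)C)cc1
F2 | step 9 | racemic anti diol, (1S,2S) enantiomer drawn: methyl 3-[1,3-dihydroxy-1-(4-TIPSO-phenyl)propan-2-yl]-2-(methoxymethoxy)-4,6-bis(TIPSO)benzoate | OC[C@H](c1c(OCOC)c(C(=O)OC)c(O[Si](C(C)C)(C(C)C)C(C)C)cc1O[Si](C(C)C)(C(C)C)C(C)C)[C@H](O)c1ccc(O[Si](C(C)C)(C(C)C)C(C)C)cc1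
F3 | step 9 | racemic trans alcohol (racemate of 17), (2R,3S) enantiomer drawn: methyl 3-(hydroxymethyl)-4,6-bis(TIPSO)-2-(4-TIPSO-phenyl)-2,3-dihydro-1-benzofuran-7-carboxylate | COC(=O)c1c(O[Si](C(C)C)(C(C)C)C(C)C)cc(O[Si](C(C)C)(C(C)C)C(C)C)c2c1O[C@@H](c1ccc(O[Si](C(C)C)(C(C)C)C(C)C)cc1)[C@@H]2CO
F4 | step 14 | 1-iodo-2,4-bis(TIPSO)benzene | Ic1ccc(O[Si](C(C)C)(C(C)C)C(C)C)cc1O[Si](C(C)C)(C(C)C)C(C)C
F5 | step 21 | 1-{(2R,3R)-3-[2,4-bis(TIPSO)benzoyl]-4,6-bis(TIPSO)-2-(4-TIPSO-phenyl)-2,3-dihydro-1-benzofuran-7-yl}-3-(phenylsulfanyl)-2-(4-TIPSO-phenyl)propan-1-one (side-chain epimers) | O=C(C(CSc1ccccc1)c1ccc(O[Si](C(C)C)(C(C)C)C(C)C)cc1)c1c(O[Si](C(C)C)(C(C)C)C(C)C)cc(O[Si](C(C)C)(C(C)C)C(C)C)c2c1O[C@@H](c1ccc(O[Si](C(C)C)(C(C)C)C(C)C)cc1)[C@@H]2C(=O)c1ccc(O[Si](C(C)C)(C(C)C)C(C)C)cc1O[Si](C(C)C)(C(C)C)C(C)C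
F6 | step 21 | 1-[(2R,3R)-3-(2,4-dihydroxybenzoyl)-4,6-dihydroxy-2-(4-hydroxyphenyl)-2,3-dihydro-1-benzofuran-7-yl]-2-(4-hydroxyphenyl)-3-(phenylsulfanyl)propan-1-one (side-chain epimers) | O=C(C(CSc1ccccc1)c1ccc(O)cc1)c1c(O)cc(O)c2c1O[C@@H](c1ccc(O)cc1)[C@@H]2C(=O)c1ccc(O)cc1O
F7 | step 21 | 1-[(2R,3R)-3-(2,4-dihydroxybenzoyl)-4,6-dihydroxy-2-(4-hydroxyphenyl)-2,3-dihydro-1-benzofuran-7-yl]-2-(4-hydroxyphenyl)-3-(phenylsulfinyl)propan-1-one (mixture of stereoisomers in the side chain) | O=C(C(CS(=O)c1ccccc1)c1ccc(O)cc1)c1c(O)cc(O)c2c1O[C@@H](c1ccc(O)cc1)[C@@H]2C(=O)c1ccc(O)cc1O
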